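**Retrosynthetic overview**
- The target is cut at C11=C12 and C11'=C12' (two Wittig reactions): a C15 triol phosphonium salt, the C10 trienedial and a C15 acetylenic phosphonium salt.
- Both C15 salts come from one enyne diol, made by Sonogashira coupling of an actinol-derived vinyl triflate with (E)-3-methylpent-2-en-4-yn-1-ol.
- Key step on the triol branch: 3-OH-directed epoxidation of the ring alkene, then templated anti-addition of water at the propargylic C6. This forms both C–O bonds and sets C5 and C6; the alkyne is then reduced to the E-alkene.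
- Ring order: no carbocycle is built. Both six-membered rings, with C3 and C3', come intact from (4R,6R)-actinol; the only ring formed is the transient oxirane, made and opened in step 7.

Assumption: (4R,6R)-actinol, (E)-3-methylpent-2-en-4-yn-1-ol and all-E 2,7-dimethylocta-2,4,6-trienedial are bought as catalogue chemicals; the SMILES encodes the all-E (3S,5S,6S,3'R) isomer (3-OH and 5-OH cis, 6-OH trans to both), and carotenoid numbering is used for positions.

**Step 1**
Reactants: 1 (4R,6R)-4-hydroxy-2,2,6-trimethylcyclohexan-1-one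
Product: 2 (4R,6R)-2,2,6-trimethyl-4-(triethylsilyloxy)cyclohexan-1-one
Conditions: Et3SiCl, imidazole, CH2Cl2, 0 °C to rt
Reagents that add atoms: chlorotriethylsilane, CC[Si](Cl)(CC)CC
Why: Imidazole-promoted silyl ether formation on the only hydroxyl masks it for the enolate chemistry and touches no stereocentre.

**Step 2**
Reactants: 2 (4R,6R)-2,2,6-trimethyl-4-(triethylsilyloxy)cyclohexan-1-one
Product: 5 (4R)-4-hydroxy-2,6,6-trimethylcyclohex-1-en-1-yl trifluoromethanesulfonate, via lithium enolate 3 (not isolated), via silyl triflate 4 (not isolated)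
Conditions: LiN(i-Pr)2, THF, −78 °C; PhNTf2, −78 °C to rt; then 1 M aq. HCl/MeOH, rt
Reagents that add atoms: N-phenylbis(trifluoromethanesulfonimide), O=S(=O)(N(c1ccccc1)S(=O)(=O)C(F)(F)F)C(F)(F)F
Why: Enolate O-triflation can occur only toward C6 because the other α-carbon is quaternary, so a single tetrasubstituted vinyl triflate forms, and the acid quench cleaves the silyl ether while the vinyl triflate and the C3 carbinol centre are unaffected.

**Step 3**
Reactants: 5 (4R)-4-hydroxy-2,6,6-trimethylcyclohex-1-en-1-yl trifluoromethanesulfonate; 6 (2E)-3-methylpent-2-en-4-yn-1-ol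
Product: 7 (2E)-5-[(4R)-4-hydroxy-2,6,6-trimethylcyclohex-1-en-1-yl]-3-methylpent-2-en-4-yn-1-ol
Conditions: Pd(PPh3)4 (5 mol %), CuI (10 mol %), i-Pr2NH, DMF, degassed, 25–45 °C
Reagents that add atoms: none
Why: Sonogashira coupling of a vinyl triflate with a terminal alkyne tolerates both free hydroxyls and keeps the E geometry of 6, giving the C15 enyne common to both halves.

**Step 4**
Reactants: 7 (2E)-5-[(4R)-4-hydroxy-2,6,6-trimethylcyclohex-1-en-1-yl]-3-methylpent-2-en-4-yn-1-ol
Product: 8 [(2E)-5-[(4R)-4-hydroxy-2,6,6-trimethylcyclohex-1-en-1-yl]-3-methylpent-2-en-4-yn-1-yl]triphenylphosphonium bromide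
Conditions: PPh3·HBr, MeOH, 0 °C to rt
Reagents that add atoms: triphenylphosphine hydrobromide, Br.P(c1ccccc1)(c1ccccc1)c1ccccc1
Why: Acid-mediated allylic substitution by the phosphine at the primary terminus (the standard Wittig-salt formation for carotenoid C15 allylic alcohols) leaves the secondary ring hydroxyl alone.

**Step 5**
Reactants: 8 [(2E)-5-[(4R)-4-hydroxy-2,6,6-trimethylcyclohex-1-en-1-yl]-3-methylpent-2-en-4-yn-1-yl]triphenylphosphonium bromide; 9 (2E,4E,6E)-2,7-dimethylocta-2,4,6-trienedial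
Product: 11 (2E,4E,6E,8E,10E)-13-[(4R)-4-hydroxy-2,6,6-trimethylcyclohex-1-en-1-yl]-2,7,11-trimethyltrideca-2,4,6,8,10-pentaen-12-ynal, via ylide 10 (not isolated)
Conditions: NaOMe, CH2Cl2/MeOH, 0 °C, 9 (3 equiv, excess recovered); then n-heptane, reflux
Reagents that add atoms: none
Why: Wittig olefination of one formyl group of the symmetrical dialdehyde (the excess suppresses double condensation) forms C11'=C12' mainly E, and the hindered Z portion isomerises on heating.

**Step 6**
Reactants: 7 (2E)-5-[(4R)-4-hydroxy-2,6,6-trimethylcyclohex-1-en-1-yl]-3-methylpent-2-en-4-yn-1-ol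
Product: 12 (2E)-5-[(4R)-4-hydroxy-2,6,6-trimethylcyclohex-1-en-1-yl]-3-methylpent-2-en-4-yn-1-yl acetate
Conditions: AcCl (1.05 equiv), 2,4,6-collidine, CH2Cl2, −78 °C
Reagents that add atoms: acetyl chloride, CC(=O)Cl
Why: Low-temperature acylation is kinetically selective for the unhindered primary allylic hydroxyl over the secondary ring hydroxyl, removing the allylic OH as a competing director while keeping the 3-OH free.

**Step 7**
Reactants: 12 (2E)-5-[(4R)-4-hydroxy-2,6,6-trimethylcyclohex-1-en-1-yl]-3-methylpent-2-en-4-yn-1-yl acetate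
Product: 14 (2E)-3-methyl-5-[(1R,2S,4S)-1,2,4-trihydroxy-2,6,6-trimethylcyclohexyl]pent-2-en-4-yn-1-yl acetate, via syn-epoxide 13 (not isolated)
Conditions: VO(acac)2 (3 mol %), t-BuOOH (1.05 equiv, decane), toluene, 0 °C to rt; then 3,5-bis(trifluoromethyl)phenylboronic acid (1.1 equiv), THF/H2O 10:1, 0 °C to rt; aq. sorbitol/Na2CO3 wash
Reagents that add atoms: tert-butyl hydroperoxide, CC(C)(C)OO; water, O
Why: Proposed new method: a one-flask, hydroxyl-directed anti-dihydroxylation whose ring-opening half is a boronic-acid-templated hydrolysis of a tetrasubstituted alkynyl epoxide, not described for such a substrate. Stage 1 is established reactivity: the pentavalent vanadium tert-butylperoxide bound to the C3 alkoxide delivers oxygen to the face of C5=C6 that carries the 3-OH, which sets C5 in 13; the side-chain alkene has no free directing OH and the alkyne is inert. Stage 2 is the new part: the electron-poor arylboronic acid condenses with the 3-OH and its boron coordinates the cis epoxide oxygen in a six-membered chelate. This polarises the C6–O bond, which is tertiary and propargylic and so far more ionisable than C5–O (whose cleavage would need a seven-membered chelate). The leaving oxygen stays clamped on its face, so water adds to C6 from the opposite face (borderline SN2, trans-diaxial opening): C6 is inverted, C5–O is never broken, and the cis-3,5-diol is freed from its boronate by the sorbitol wash. Because C7≡C8 is still an alkyne, the furanoid 5,8-epoxide rearrangement typical of vinyl-substituted 5,6-epoxides cannot occur. Closest known reaction types: VO(acac)2/t-BuOOH directed epoxidation of homoallylic alcohols, borinic- and boronic-acid-catalysed regioselective opening of epoxy alcohols, and acid-catalysed anti-hydrolysis of epoxides.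

**Step 8**
Reactants: 14 (2E)-3-methyl-5-[(1R,2S,4S)-1,2,4-trihydroxy-2,6,6-trimethylcyclohexyl]pent-2-en-4-yn-1-yl acetate
Product: 15 (2E,4E)-3-methyl-5-[(1S,2S,4S)-1,2,4-trihydroxy-2,6,6-trimethylcyclohexyl]penta-2,4-dien-1-ol
Conditions: NaAlH2(OCH2CH2OCH3)2 (6 equiv), THF, 0 °C to rt; aq. potassium sodium tartrate
Reagents that add atoms: none
Why: Alkoxide-directed trans-hydroalumination of the propargylic alcohol and protonolysis give the E-C7=C8 alkene, the same hydride cleaves the acetate (ester reduction), and no stereocentre changes (the C6 descriptor changes only because the CIP priorities change).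

**Step 9**
Reactants: 15 (2E,4E)-3-methyl-5-[(1S,2S,4S)-1,2,4-trihydroxy-2,6,6-trimethylcyclohexyl]penta-2,4-dien-1-ol
Product: 17 [(2E,4E)-3-methyl-5-[(1S,2S,4S)-1,2,4-trihydroxy-2,6,6-trimethylcyclohexyl]penta-2,4-dien-1-yl]triphenylphosphonium bromide, via allylic bromide 16 (not isolated)
Conditions: N-bromosuccinimide, Me2S, CH2Cl2/THF, −20 to 0 °C; then PPh3, rt
Reagents that add atoms: N-bromosuccinimide, O=C1CCC(=O)N1Br; triphenylphosphine, P(c1ccccc1)(c1ccccc1)c1ccccc1
Why: Corey–Kim halogenation converts only the primary allylic alcohol to the bromide under neutral conditions (the saturated secondary and the tertiary hydroxyls do not react), and SN2 quaternisation of the phosphine then gives the salt without the acid that would ionise the tertiary allylic C6–OH.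

**Step 10**
Reactants: 17 [(2E,4E)-3-methyl-5-[(1S,2S,4S)-1,2,4-trihydroxy-2,6,6-trimethylcyclohexyl]penta-2,4-dien-1-yl]triphenylphosphonium bromide; 11 (2E,4E,6E,8E,10E)-13-[(4R)-4-hydroxy-2,6,6-trimethylcyclohex-1-en-1-yl]-2,7,11-trimethyltrideca-2,4,6,8,10-pentaen-12-ynal
Product: 19 (all-E)-(3S,5S,6S,3'R)-7',8'-didehydro-5,6-dihydro-β,β-carotene-3,5,6,3'-tetrol, via ylide 18 (not isolated)
Conditions: 17 (1.2 equiv), NaOMe, CH2Cl2/MeOH, 0 °C to rt, argon, dark; then EtOH, reflux; crystallisation or preparative HPLC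
Reagents that add atoms: none
Why: Wittig olefination joins the two halves at C11=C12 with the hydroxyls free, the hindered Z isomer isomerises on heating, and no stereocentre is involved.

**Compound list**
1 | (4R,6R)-4-hydroxy-2,2,6-trimethylcyclohexan-1-one ((4R,6R)-actinol) | O=C1C(C)(C)C[C@H](O)C[C@H]1C | starting material
2 | (4R,6R)-2,2,6-trimethyl-4-(triethylsilyloxy)cyclohexan-1-one | O=C1C(C)(C)C[C@H](O[Si](CC)(CC)CC)C[C@H]1C | intermediate
3 | lithium (4R)-2,6,6-trimethyl-4-(triethylsilyloxy)cyclohex-1-en-1-olate | [Li+].[O-]C1=C(C)C[C@@H](O[Si](CC)(CC)CC)CC1(C)C | intermediate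
4 | (4R)-2,6,6-trimethyl-4-(triethylsilyloxy)cyclohex-1-en-1-yl trifluoromethanesulfonate | O=S(=O)(OC1=C(C)C[C@@H](O[Si](CC)(CC)CC)CC1(C)C)C(F)(F)F | intermediate
5 | (4R)-4-hydroxy-2,6,6-trimethylcyclohex-1-en-1-yl trifluoromethanesulfonate | O=S(=O)(OC1=C(C)C[C@@H](O)CC1(C)C)C(F)(F)F | intermediate
6 | (2E)-3-methylpent-2-en-4-yn-1-ol | C#C/C(C)=C/CO | starting material
7 | (2E)-5-[(4R)-4-hydroxy-2,6,6-trimethylcyclohex-1-en-1-yl]-3-methylpent-2-en-4-yn-1-ol | OC/C=C(C)/C#CC1=C(C)C[C@@H](O)CC1(C)C | intermediate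
8 | [(2E)-5-[(4R)-4-hydroxy-2,6,6-trimethylcyclohex-1-en-1-yl]-3-methylpent-2-en-4-yn-1-yl]triphenylphosphonium bromide | [Br-].C(/C=C(C)/C#CC1=C(C)C[C@@H](O)CC1(C)C)[P+](c1ccccc1)(c1ccccc1)c1ccccc1 | intermediate
9 | (2E,4E,6E)-2,7-dimethylocta-2,4,6-trienedial | O=C/C(C)=C/C=C/C=C(C)/C=O | starting material
10 | phosphonium ylide of 8 (C11' carbanion next to PPh3) | [CH-](/C=C(C)/C#CC1=C(C)C[C@@H](O)CC1(C)C)[P+](c1ccccc1)(c1ccccc1)c1ccccc1 | intermediate
11 | (2E,4E,6E,8E,10E)-13-[(4R)-4-hydroxy-2,6,6-trimethylcyclohex-1-en-1-yl]-2,7,11-trimethyltrideca-2,4,6,8,10-pentaen-12-ynal (C25 aldehyde) | CC1=C(C#C/C(C)=C/C=C/C(C)=C/C=C/C=C(C)/C=O)C(C)(C)C[C@H](O)C1 | intermediate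
12 | (2E)-5-[(4R)-4-hydroxy-2,6,6-trimethylcyclohex-1-en-1-yl]-3-methylpent-2-en-4-yn-1-yl acetate | CC(=O)OC/C=C(C)/C#CC1=C(C)C[C@@H](O)CC1(C)C | intermediate
13 | (2E)-5-[(1S,4S,6S)-4-hydroxy-2,2,6-trimethyl-7-oxabicyclo[4.1.0]heptan-1-yl]-3-methylpent-2-en-4-yn-1-yl acetate (epoxide oxygen cis to the ring OH) | CC(=O)OC/C=C(C)/C#C[C@@]12C(C)(C)C[C@H](O)C[C@]1(C)O2 | intermediate
14 | (2E)-3-methyl-5-[(1R,2S,4S)-1,2,4-trihydroxy-2,6,6-trimethylcyclohexyl]pent-2-en-4-yn-1-yl acetate | CC(=O)OC/C=C(C)/C#C[C@]1(O)C(C)(C)C[C@H](O)C[C@]1(C)O | intermediate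
15 | (2E,4E)-3-methyl-5-[(1S,2S,4S)-1,2,4-trihydroxy-2,6,6-trimethylcyclohexyl]penta-2,4-dien-1-ol | OC/C=C(C)/C=C/[C@]1(O)C(C)(C)C[C@H](O)C[C@]1(C)O | intermediate
16 | (1S,2S,4S)-1-[(1E,3E)-5-bromo-3-methylpenta-1,3-dien-1-yl]-2,6,6-trimethylcyclohexane-1,2,4-triol | BrC/C=C(C)/C=C/[C@]1(O)C(C)(C)C[C@H](O)C[C@]1(C)O | intermediate
17 | [(2E,4E)-3-methyl-5-[(1S,2S,4S)-1,2,4-trihydroxy-2,6,6-trimethylcyclohexyl]penta-2,4-dien-1-yl]triphenylphosphonium bromide | [Br-].C(/C=C(C)/C=C/[C@]1(O)C(C)(C)C[C@H](O)C[C@]1(C)O)[P+](c1ccccc1)(c1ccccc1)c1ccccc1 | intermediate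
18 | phosphonium ylide of 17 (C11 carbanion next to PPh3) | [CH-](/C=C(C)/C=C/[C@]1(O)C(C)(C)C[C@H](O)C[C@]1(C)O)[P+](c1ccccc1)(c1ccccc1)c1ccccc1 | intermediate
19 | (all-E)-(3S,5S,6S,3'R)-7',8'-didehydro-5,6-dihydro-β,β-carotene-3,5,6,3'-tetrol | CC1=C(C#C/C(C)=C/C=C/C(C)=C/C=C/C=C(C)/C=C/C=C(C)/C=C/[C@]2(O)C(C)(C)C[C@H](O)C[C@]2(C)O)C(C)(C)C[C@H](O)C1 | target

**Step count**
Total: 10 steps. Longest linear sequence: 8 steps (1, 2, 3, 6, 7, 8, 9, 10).

**Three steps most likely to fail**

Step 7 (the proposed new step). The risks are sluggish opening, partial SN1 character at C6 (C6 epimer, or water adding at C8 of the propargyl/allenyl system), and attack at C5.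

Step 9. The risks are ionisation of the tertiary allylic C6–OH or of the dienyl bromide (5,8-cyclisation, SN2' products), scrambling of the C9 geometry, and poor solubility of the tetraol. The fallback reverses the polarity of the last coupling and sets out from 15 and 11. MnO2 in CH2Cl2 oxidises only the primary allylic alcohol of 15 to the trihydroxy dienal F1. In parallel, NaBH4 reduces 11 to the C25 alcohol F2, and PPh3·HBr converts it to the C25 phosphonium bromide F3; this half has no acid-labile tertiary allylic alcohol. Wittig reaction of F3 with F1 (NaOMe, CH2Cl2/MeOH) forms the same C11=C12 bond and comes back to the route at 19.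

Step 10. The risks are low conversion of the polyhydroxylated ylide with the precious C25 aldehyde and Z isomers in the product, including the easily formed 9'Z acetylenic isomer. The fallback changes the order of fragment union and sets out from 17 and 9. Ylide 18 is first condensed with a threefold excess of the small, reactive dialdehyde 9 to give the triol C25 aldehyde F4. The robust acetylenic ylide 10, made from 8 with NaOMe, is then used for the last olefination, which now forms C11'=C12', and the fallback comes back to the route at 19.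

**Further compounds**
F1 | step 9 | (2E,4E)-3-methyl-5-[(1S,2S,4S)-1,2,4-trihydroxy-2,6,6-trimethylcyclohexyl]penta-2,4-dienal | O=C/C=C(C)/C=C/[C@]1(O)C(C)(C)C[C@H](O)C[C@]1(C)O
F2 | step 9 | (2E,4E,6E,8E,10E)-13-[(4R)-4-hydroxy-2,6,6-trimethylcyclohex-1-en-1-yl]-2,7,11-trimethyltrideca-2,4,6,8,10-pentaen-12-yn-1-ol | CC1=C(C#C/C(C)=C/C=C/C(C)=C/C=C/C=C(C)/CO)C(C)(C)C[C@H](O)C1
F3 | step 9 | [(2E,4E,6E,8E,10E)-13-[(4R)-4-hydroxy-2,6,6-trimethylcyclohex-1-en-1-yl]-2,7,11-trimethyltrideca-2,4,6,8,10-pentaen-12-yn-1-yl]triphenylphosphonium bromide | [Br-].CC1=C(C#C/C(C)=C/C=C/C(C)=C/C=C/C=C(C)/C[P+](c2ccccc2)(c2ccccc2)c2ccccc2)C(C)(C)C[C@H](O)C1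
F4 | step 10 | (2E,4E,6E,8E,10E,12E)-2,7,11-trimethyl-13-[(1S,2S,4S)-1,2,4-trihydroxy-2,6,6-trimethylcyclohexyl]trideca-2,4,6,8,10,12-hexaenal | O=C/C(C)=C/C=C/C=C(C)/C=C/C=C(C)/C=C/[C@]1(O)C(C)(C)C[C@H](O)C[C@]1(C)O
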